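The ten-membered ring is made by opening a bicycle, not by cyclisation. C6, the future angelate-bearing carbinol, and C10, the methyl-bearing epoxide carbon, lie opposite each other across C7–C9; bonding them gives a trans-fused bicycle of a cyclopentane (C6–C10) and a cycloheptene (C10, C1–C6), whose small ring forces the C4=C5 alkene to be Z. One base-triggered fragmentation of this bicycle, carrying a tertiary C6 hydroxyl and an anti-periplanar C1 mesylate, cleaves C6–C10 and releases the C6 ketone, the E C1=C10 alkene and the macrocycle together. Pyruvate aldol at C7, lactonisation onto O8, C6 reduction, double angeloylation and C1=C10 epoxidation complete the target.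

Key step: step 9

Remark: germacrane numbering is used throughout (ring C1–C10, lactone carbons C11–C13, C14 on C10, C15 on C4); the carbinol C1 made in step 1 is assumed to form without stereocontrol, so its configuration is left open in 3–6 and 8–10 and fixed in step 7, and because C1, C6 and C10 all become trigonal in step 9, a minor C10 epimer from step 3 that keeps the same mutual C1/C6/C10 relationship would lead to the same compound 15.

Step 1
Reactants: 1 (S)-4-(tert-butyldimethylsilyloxy)cyclopent-2-enone; 2 4-methylpent-4-enal
Product: 3 (4S)-4-(tert-butyldimethylsilyloxy)-2-(1-hydroxy-4-methylpent-4-en-1-yl)cyclopent-2-en-1-one (both C1 epimers)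
Conditions: PBu3 (20 mol%), 1,1'-bi-2-naphthol (10 mol%), THF, rt
Reagents that add atoms: none
Why: Phosphine-catalysed Morita–Baylis–Hillman reaction: PBu3 adds to the enone β-carbon (future C9), the resulting enolate attacks the aldehyde through the α-carbon (future C10) and the phosphine is expelled, which forms the C10–C1 bond; the new C1 carbinol is expected as a mixture of epimers, tolerated because C1 is flattened in step 6 and reset in step 7.

Step 2
Reactants: 3 Morita–Baylis–Hillman adduct
Product: 4 (4S)-4-(tert-butyldimethylsilyloxy)-2-[4-methyl-1-(triethylsilyloxy)pent-4-en-1-yl]cyclopent-2-en-1-one (both C1 epimers)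
Conditions: Et3SiCl, imidazole, DMF, 0 °C
Reagents that add atoms: chlorotriethylsilane, CC[Si](Cl)(CC)CC
Why: Standard silyl ether protection of a secondary alcohol, needed so that the enolate of step 3 is not quenched and the step 3 product cannot undergo retro-aldol cleavage; the triethylsilyl ether can later be removed by mild acid without touching the C8 tert-butyldimethylsilyl ether, and no stereocentre is affected.

Step 3
Reactants: 4 triethylsilyl-protected enone
Product: 6 (2R,4R)-4-(tert-butyldimethylsilyloxy)-2-methyl-2-[4-methyl-1-(triethylsilyloxy)pent-4-en-1-yl]cyclopentan-1-one (methyl trans to the ring silyloxy group; both C1 epimers), via lithium enolate 5 (not isolated)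
Conditions: LiBH(s-Bu)3, THF, −78 °C; then MeI, DMPU, −78 to −30 °C
Reagents that add atoms: iodomethane, CI
Why: Reductive alkylation of an enone: LiBH(s-Bu)3 delivers hydride in a 1,4-fashion to C9 to give the regiodefined tetrasubstituted lithium enolate 5, which is C-methylated at C10 preferentially on the ring face opposite the C8 silyloxy group, so that the C10 methyl is trans to that group; the quaternary centre cannot epimerise later.

Step 4
Reactants: 6 α-methyl ketone; 7 vinylmagnesium bromide
Product: 9 (1S,2R,4R)-4-(tert-butyldimethylsilyloxy)-1-ethenyl-2-(1-hydroxy-4-methylpent-4-en-1-yl)-2-methylcyclopentan-1-ol (ring hydroxyl cis to the C10 side chain and to the silyloxy group; both C1 epimers), via triethylsilyl ether 8 (not isolated)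
Conditions: LaCl3·2LiCl (30 mol%), THF, −78 to −40 °C; crude product: PPTS (cat.), MeOH, 0 °C
Reagents that add atoms: none
Why: Grignard 1,2-addition to a ketone, promoted by the lanthanum salt to suppress enolisation toward C7 and loss of the β-silyloxy group; the vinyl group should enter the C6 carbonyl from the face of the small C10 methyl, anti to both the bulky C10 side chain and the C8 silyloxy group, giving the C6 hydroxyl cis to the side chain (the relationship that later makes the ring fusion trans), and acid-catalysed methanolysis then cleaves only the more labile triethylsilyl ether of 8.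

Step 5
Reactants: 9 monocyclic diene diol
Product: 10 trans-fused (6S,8R,10R)-8-(tert-butyldimethylsilyloxy)-6,10-cyclogermacr-4-ene-1,6-diol (C10 methyl anti to C6 hydroxyl; both C1 epimers)
Conditions: second-generation Grubbs catalyst (5 mol%), PhMe, 80 °C
Reagents that add atoms: none
Why: Ring-closing metathesis between the C6 vinyl group and the 1,1-disubstituted alkene of the side chain, driven by loss of ethylene, closes the seven-membered ring with a trisubstituted C4=C5 bond that can only be Z in a cycloheptene; no stereocentre is formed and the trans ring fusion follows from the configurations set in steps 3 and 4.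

Step 6
Reactants: 10 bicyclic diol
Product: 11 trans-fused (6S,8R,10S)-8-(tert-butyldimethylsilyloxy)-6-hydroxy-6,10-cyclogermacr-4-en-1-one
Conditions: Dess–Martin periodinane, NaHCO3, CH2Cl2, 0 °C to rt
Reagents that add atoms: none
Why: Dess–Martin oxidation of the secondary C1 carbinol under buffered, non-basic conditions (the tertiary allylic C6 hydroxyl cannot be oxidised and the β-hydroxy ketone is not exposed to base that would trigger retro-aldol cleavage) merges both C1 epimers into a single ketone.

Step 7
Reactants: 11 β-hydroxy ketone
Product: 12 trans-fused (1S,6S,8R,10R)-8-(tert-butyldimethylsilyloxy)-6,10-cyclogermacr-4-ene-1,6-diol (C1 hydroxyl cis to C10 methyl, anti to C6 hydroxyl)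
Conditions: Me4NBH(OAc)3, MeCN/AcOH (1:1), −30 °C
Reagents that add atoms: none
Why: Hydroxyl-directed Evans–Saksena reduction: the C6 hydroxyl binds the triacetoxyborohydride and delivers hydride intramolecularly to the face of the C1 carbonyl on which it sits, which is also the face opposite the axial C10 methyl, so the 1,3-anti diol with the C1 hydroxyl cis to the C10 methyl (equatorial on the seven-membered ring) is expected.

Step 8
Reactants: 12 anti-1,3-diol
Product: 13 trans-fused (1S,6S,8R,10R)-8-(tert-butyldimethylsilyloxy)-6-hydroxy-6,10-cyclogermacr-4-en-1-yl methanesulfonate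
Conditions: MsCl, Et3N, CH2Cl2, −20 to 0 °C
Reagents that add atoms: methanesulfonyl chloride, CS(=O)(=O)Cl
Why: Sulfonylation of an alcohol: the secondary C1 hydroxyl is mesylated with retention (only the O–H bond reacts) while the hindered tertiary C6 hydroxyl stays free at low temperature, giving the fragmentation substrate.

Step 9
Reactants: 13 hydroxy mesylate
Product: 15 (8R,1(10)E,4Z)-8-(tert-butyldimethylsilyloxy)germacra-1(10),4-dien-6-one, via potassium alkoxide 14 (not isolated)
Conditions: KOt-Bu (1.05 equiv), THF, −40 to 0 °C
Reagents that add atoms: none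
Why: The base removes the proton of the tertiary C6 hydroxyl, and in alkoxide 14 the oxygen lone pair, the C6–C10 σ bond and the C1–O(mesylate) bond are anti-periplanar, so C6=O forms, C6–C10 breaks, C1=C10 forms and mesylate leaves in one concerted event that merges the five- and seven-membered rings into the ten-membered ring. The closest known reaction type is the Grob (Wharton) fragmentation of cyclic 1,3-diol monosulfonates, familiar from decalin-1,3-diol derivatives that open to E-cyclodecenones. No ring is closed by bond formation, so no closure mode applies: the macrocycle appears because the bond shared by the two small rings is cut. No stereocentre is created; C1, C6 and C10 become trigonal and C8 is not touched. The step needs E geometry at C1=C10, and the substrate secures it because the trans ring fusion holds C9 equatorial on the seven-membered ring, hence anti to C2 across C10–C1, while the equatorial C1 mesylate set in steps 7 and 8 is the only group anti to C6–C10; the Z geometry of C4=C5 is carried over unchanged from the cycloheptene. Only a slight excess of base is used so that the β-silyloxy enone 15 is not exposed to base that could expel the C8 silyloxy group.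

Step 10
Reactants: 15 ten-membered dienone
Product: 16 (8R,1(10)E,4Z)-8-(tert-butyldimethylsilyloxy)-6-(trimethylsilyloxy)germacra-1(10),4,6-triene (C6=C7 geometry left open)
Conditions: LiN(i-Pr)2, Me3SiCl (in situ), THF, −78 °C; Et3N, pentane, non-aqueous work-up
Reagents that add atoms: chlorotrimethylsilane, C[Si](C)(C)Cl
Why: Kinetic enolisation with an amide base at the only sp3 α-carbon (C7; α'-deprotonation of an enone is faster than γ-deprotonation) in the presence of the silyl chloride (in situ quench), so that the cross-conjugated enolate is trapped as the enol silane before it can expel the C8 silyloxy group; no stereocentre is formed and the C6=C7 geometry is not critical for step 11.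

Step 11
Reactants: 16 enol silane; 17 methyl pyruvate
Product: 19 methyl (7R,8R,11R,1(10)E,4Z)-8-(tert-butyldimethylsilyloxy)-11-hydroxy-6-oxogermacra-1(10),4-dien-12-oate, via trimethylsilyl ether 18 (not isolated)
Conditions: Cu(OTf)2 (10 mol%), 2,2'-(propane-2,2-diyl)bis[(4R)-4-tert-butyl-4,5-dihydro-1,3-oxazole] (11 mol%), THF, −78 °C; then 1 M HCl, THF, 0 °C
Reagents that add atoms: none
Why: Catalytic enantioselective Mukaiyama aldol addition to a pyruvate ester held as a five-membered chelate on the bis(oxazoline) complex of Cu(OTf)2: the (R,R)-ligand is chosen to leave the re face of the ketone open, which sets C11 as R, the open transition state of this reaction type favours the syn adduct (C8 on C7 syn to the C11 hydroxyl along the C6–C7–C11–C12 chain) from either enol silane geometry, and attack on the ring face away from the neighbouring C8 silyloxy group places the new C7–C11 bond trans to O8, so catalyst and substrate preferences should reinforce each other; acidic work-up hydrolyses the silyl ether 18.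

Step 12
Reactants: 19 aldol adduct
Product: 21 (7R,8R,11R,1(10)E,4Z)-11-hydroxy-6-oxogermacra-1(10),4-dien-12,8-olide (trans-fused γ-lactone), via hydroxy ester 20 (not isolated)
Conditions: HF·pyridine, pyridine, THF, 0 °C to rt; then PPTS (cat.), PhMe, 40 °C
Reagents that add atoms: none
Why: Acid-mediated desilylation with HF·pyridine (no base, so neither retro-aldol cleavage nor β-elimination is triggered) frees the C8 hydroxyl of 20, which closes the trans-fused γ-lactone by intramolecular transesterification of the C12 methyl ester (5-exo-trig); with C6 still a ketone the C8 hydroxyl is the only one that can reach C12 in a five-membered ring, and no stereocentre changes.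

Step 13
Reactants: 21 keto lactone
Product: 23 (6R,7R,8R,11R,1(10)E,4Z)-6,11-dihydroxygermacra-1(10),4-dien-12,8-olide, via diethylborinate 22 (not isolated)
Conditions: Et2BOMe, THF/MeOH (4:1), −78 °C; NaBH4, −78 °C; AcOH, then MeOH co-evaporation
Reagents that add atoms: none
Why: Narasaka–Prasad chelation-controlled reduction: the diethylboryl group bridges the C11 oxygen and the C6 carbonyl in a six-membered chelate cis-fused to the lactone, and borohydride attacks C6 from the exposed face that carries H7 and the C13 methyl, giving the 1,3-syn diol with the 6R configuration; the boron-activated β,β-disubstituted enone is reduced in the 1,2-sense and the lactone is inert at −78 °C.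

Step 14
Reactants: 23 diol lactone; 24 angelic anhydride ((Z)-2-methylbut-2-enoic anhydride)
Product: 25 (6R,7S,8R,11R,1(10)E,4Z)-6,11-bis(angeloyloxy)germacra-1(10),4-dien-12,8-olide
Conditions: 24 (4 equiv), THF, −78 °C; LiN(SiMe3)2 (2.3 equiv) added last, −78 to −20 °C
Reagents that add atoms: none
Why: Acylation of lithium alkoxides with a symmetrical anhydride (esterification) converts the secondary allylic C6 hydroxyl and the tertiary C11 hydroxyl into angelates without a nucleophilic amine catalyst, which avoids Z-to-E isomerisation to tiglates; the base is added last so that each alkoxide is acylated as it forms and cannot translactonise, and no stereocentre is touched.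

Step 15
Reactants: 25 bis-angelate
Product: 26 (1R,6R,7S,8R,10R,11R,4Z)-6,11-bis(angeloyloxy)-1,10-epoxygermacr-4-en-12,8-olide (target)
Conditions: 1,2:4,5-di-O-isopropylidene-β-D-erythro-2,3-hexodiulo-2,6-pyranose (30 mol%), 2KHSO5·KHSO4·K2SO4, K2CO3, Bu4NHSO4 (cat.), MeCN/CH2(OMe)2–aq. Na2B4O7 buffer (pH 10.5), 0 °C
Reagents that add atoms: potassium peroxymonosulfate, [K+].[O-]S(=O)(=O)OO
Why: Shi asymmetric epoxidation through a chiral dioxirane and a spiro transition state: the electron-rich E-trisubstituted C1=C10 bond reacts in preference to C4=C5 (deactivated by the allylic acyloxy group) and to the electron-poor angelate alkenes, the D-fructose-derived ketone is the enantiomer whose facial preference for an E-trisubstituted alkene of this substitution pattern corresponds to the (1R,10R)-epoxide, and the E geometry is transferred into the trans relationship of C2 and C9 on the oxirane.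

Compound list
1 | (S)-4-(tert-butyldimethylsilyloxy)cyclopent-2-enone | O=C1C=C[C@@H](O[Si](C)(C)C(C)(C)C)C1 | starting material
2 | 4-methylpent-4-enal | CC(=C)CCC=O | starting material
3 | (4S)-4-(tert-butyldimethylsilyloxy)-2-(1-hydroxy-4-methylpent-4-en-1-yl)cyclopent-2-en-1-one, C1 epimers | CC(=C)CCC(O)C1=C[C@@H](O[Si](C)(C)C(C)(C)C)CC1=O | intermediate
4 | (4S)-4-(tert-butyldimethylsilyloxy)-2-[4-methyl-1-(triethylsilyloxy)pent-4-en-1-yl]cyclopent-2-en-1-one, C1 epimers | CC(=C)CCC(O[Si](CC)(CC)CC)C1=C[C@@H](O[Si](C)(C)C(C)(C)C)CC1=O | intermediate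
5 | lithium enolate (C6–OLi, C6=C10) from 1,4-reduction of 4, not isolated | [Li]OC1=C(C(O[Si](CC)(CC)CC)CCC(C)=C)C[C@@H](O[Si](C)(C)C(C)(C)C)C1 | intermediate
6 | (2R,4R)-4-(tert-butyldimethylsilyloxy)-2-methyl-2-[4-methyl-1-(triethylsilyloxy)pent-4-en-1-yl]cyclopentan-1-one, C1 epimers | C[C@]1(C(O[Si](CC)(CC)CC)CCC(C)=C)C[C@@H](O[Si](C)(C)C(C)(C)C)CC1=O | intermediate
7 | vinylmagnesium bromide | C=C[Mg]Br | starting material
8 | (1S,2R,4R)-4-(tert-butyldimethylsilyloxy)-1-ethenyl-2-methyl-2-[4-methyl-1-(triethylsilyloxy)pent-4-en-1-yl]cyclopentan-1-ol, C1 epimers, not isolated | C[C@]1(C(O[Si](CC)(CC)CC)CCC(C)=C)C[C@@H](O[Si](C)(C)C(C)(C)C)C[C@]1(O)C=C | intermediate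
9 | (1S,2R,4R)-4-(tert-butyldimethylsilyloxy)-1-ethenyl-2-(1-hydroxy-4-methylpent-4-en-1-yl)-2-methylcyclopentan-1-ol, C1 epimers | C[C@]1(C(O)CCC(C)=C)C[C@@H](O[Si](C)(C)C(C)(C)C)C[C@]1(O)C=C | intermediate
10 | trans-fused (6S,8R,10R)-8-(tert-butyldimethylsilyloxy)-6,10-cyclogermacr-4-ene-1,6-diol, C1 epimers | C[C@]12C[C@@H](O[Si](C)(C)C(C)(C)C)C[C@]1(O)C=C(C)CCC2O | intermediate
11 | trans-fused (6S,8R,10S)-8-(tert-butyldimethylsilyloxy)-6-hydroxy-6,10-cyclogermacr-4-en-1-one | C[C@]12C[C@@H](O[Si](C)(C)C(C)(C)C)C[C@]1(O)C=C(C)CCC2=O | intermediate
12 | trans-fused (1S,6S,8R,10R)-8-(tert-butyldimethylsilyloxy)-6,10-cyclogermacr-4-ene-1,6-diol | C[C@]12C[C@@H](O[Si](C)(C)C(C)(C)C)C[C@]1(O)C=C(C)CC[C@@H]2O | intermediate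
13 | trans-fused (1S,6S,8R,10R)-8-(tert-butyldimethylsilyloxy)-6-hydroxy-6,10-cyclogermacr-4-en-1-yl methanesulfonate | C[C@]12C[C@@H](O[Si](C)(C)C(C)(C)C)C[C@]1(O)C=C(C)CC[C@@H]2OS(C)(=O)=O | intermediate
14 | potassium C6 alkoxide of 13, not isolated | C[C@]12C[C@@H](O[Si](C)(C)C(C)(C)C)C[C@]1([O-])C=C(C)CC[C@@H]2OS(C)(=O)=O.[K+] | intermediate
15 | (8R,1(10)E,4Z)-8-(tert-butyldimethylsilyloxy)germacra-1(10),4-dien-6-one | O=C1/C=C(/C)CC/C=C(\C)C[C@@H](O[Si](C)(C)C(C)(C)C)C1 | intermediate
16 | (8R,1(10)E,4Z)-8-(tert-butyldimethylsilyloxy)-6-(trimethylsilyloxy)germacra-1(10),4,6-triene, C6=C7 geometry open | C[Si](C)(C)OC(/C=C(/C)CC/C=C(\C)C1)=C[C@@H]1O[Si](C)(C)C(C)(C)C | intermediate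
17 | methyl pyruvate | COC(=O)C(C)=O | starting material
18 | 11-O-trimethylsilyl ether of 19, not isolated | O=C1/C=C(/C)CC/C=C(\C)C[C@@H](O[Si](C)(C)C(C)(C)C)[C@@H]1[C@@](C)(O[Si](C)(C)C)C(=O)OC | intermediate
19 | methyl (7R,8R,11R,1(10)E,4Z)-8-(tert-butyldimethylsilyloxy)-11-hydroxy-6-oxogermacra-1(10),4-dien-12-oate | O=C1/C=C(/C)CC/C=C(\C)C[C@@H](O[Si](C)(C)C(C)(C)C)[C@@H]1[C@@](C)(O)C(=O)OC | intermediate
20 | methyl (7R,8R,11R,1(10)E,4Z)-8,11-dihydroxy-6-oxogermacra-1(10),4-dien-12-oate, not isolated | O=C1/C=C(/C)CC/C=C(\C)C[C@@H](O)[C@@H]1[C@@](C)(O)C(=O)OC | intermediate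
21 | (7R,8R,11R,1(10)E,4Z)-11-hydroxy-6-oxogermacra-1(10),4-dien-12,8-olide | O=C1/C=C(/C)CC/C=C(\C)C[C@H]2OC(=O)[C@](C)(O)[C@H]12 | intermediate
22 | 11-O-diethylboryl derivative of 21, not isolated | O=C1/C=C(/C)CC/C=C(\C)C[C@H]2OC(=O)[C@](C)(OB(CC)CC)[C@H]12 | intermediate
23 | (6R,7R,8R,11R,1(10)E,4Z)-6,11-dihydroxygermacra-1(10),4-dien-12,8-olide | O[C@@H]1/C=C(/C)CC/C=C(\C)C[C@H]2OC(=O)[C@](C)(O)[C@H]12 | intermediate
24 | angelic anhydride, (Z)-2-methylbut-2-enoic anhydride | C/C=C(/C)C(=O)OC(=O)/C(C)=C\C | starting material
25 | (6R,7S,8R,11R,1(10)E,4Z)-6,11-bis(angeloyloxy)germacra-1(10),4-dien-12,8-olide | C/C=C(/C)C(=O)O[C@@H]1/C=C(/C)CC/C=C(\C)C[C@H]2OC(=O)[C@](C)(OC(=O)/C(C)=C\C)[C@H]12 | intermediate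
26 | (1R,6R,7S,8R,10R,11R,4Z)-6,11-bis(angeloyloxy)-1,10-epoxygermacr-4-en-12,8-olide | C/C=C(/C)C(=O)O[C@@H]1/C=C(/C)CC[C@H]2O[C@]2(C)C[C@H]2OC(=O)[C@](C)(OC(=O)/C(C)=C\C)[C@H]12 | target

Total step count: 15. Longest linear sequence: 15 steps (from 1).

Steps most likely to fail

Step 9. Once the ring has opened, residual base may enolise the new ketone toward C7 and expel the C8 silyloxy group or shift the C4=C5 double bond, and slow alkoxide formation would let simple elimination of the mesylate compete. The fallback sets out from 13 and runs the opening as a fragmentation–reduction: KN(SiMe3)2 in THF at −78 °C with LiBH4 present, warming to 0 °C, so that the ketone is reduced as soon as it is released and the product is isolated as the base-stable allylic alcohol (8R,1(10)E,4Z)-8-(tert-butyldimethylsilyloxy)germacra-1(10),4-dien-6-ol F1 (both C6 epimers). Oxidation of the allylic alcohol with MnO2 in CH2Cl2 at rt then returns the route to 15.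

Step 11. The hindered macrocyclic enol silane may add sluggishly to the chelated pyruvate, or the facial preference of the ring at C7 may oppose that of the catalyst, so that mixtures at C7 and C11 result. The fallback sets out from 15 and bypasses 16: the kinetic lithium enolate (LiN(i-Pr)2, THF, −78 °C) is added directly to 17 in a closed, lithium-chelated aldol transition state under substrate control, and comes back to the route at 19 after separation of any C11 epimer. This fallback makes no compound outside the list (F0).

Step 15. The macrocycle may present mainly the wrong face of C1=C10 to the dioxirane, or oxidation of C4=C5 may compete in the fully acylated compound.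

Further compounds
F1 | step 9 | (8R,1(10)E,4Z)-8-(tert-butyldimethylsilyloxy)germacra-1(10),4-dien-6-ol, C6 epimers | OC1/C=C(/C)CC/C=C(\C)C[C@@H](O[Si](C)(C)C(C)(C)C)C1
F0 | step 11 | none | none
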